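**Assumption:** the run of carbons in the target SMILES is read as 19 CH2 groups between the stereocentre and the ester oxygen. The target is therefore (S)-20-methyldocosyl 2,3-dihydroxybenzoate, C30H52O4, with a single stereocentre, (S). Its CIP priority order is chain CH2 > ethyl > methyl > H.

## Retrosynthetic overview
- The target has no rings, so no ring-forming steps are needed.
- Disconnect the ester by lipase transesterification to (S)-20-methyldocosan-1-ol and methyl 2,3-dihydroxybenzoate, so the catechol needs no protecting groups.
- Disconnect the alcohol into three pieces joined by two Li2CuCl4-catalysed Grignard/alkyl-electrophile couplings: a chiral C5 unit, a C5 chain (from 1-bromo-5-chloropentane) and a C12 unit (from 12-bromododecanol as its TBS ether).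
- Set the only stereocentre at the start by Cu/Josiphos asymmetric conjugate addition of MeMgBr to ethyl (E)-pent-2-enoate. It is remote from every later reaction centre, so it cannot be scrambled.

## Route

**Step 1**
Reactants: 1 (ethyl (E)-pent-2-enoate), 2 (methylmagnesium bromide)
Product: 3 (ethyl (S)-3-methylpentanoate)
Conditions: CuBr·SMe2 (5 mol%), tBu-Josiphos (6 mol%), MeMgBr (1.5 equiv, slow addition), t-BuOMe, −75 °C, 4 h; MeOH quench, then aq. NH4Cl.
Reagents that add atoms: methylmagnesium bromide, C[Mg]Br.
Why: Cu/Josiphos-catalysed asymmetric conjugate addition of a Grignard reagent to an α,β-unsaturated ester delivers Me to one face of the (E)-enoate and creates the β-stereocentre. The ligand enantiomer that gives the (S)-ester is chosen in a pilot run and checked by chiral GC against the racemic ester. The low temperature and Cu catalysis suppress 1,2-addition to the ester.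

**Step 2**
Reactant: 3
Product: 4 ((S)-3-methylpentan-1-ol)
Conditions: LiAlH4 (0.6 equiv), Et2O, 0 °C → rt, 2 h; Fieser work-up.
Reagents that add atoms: none.
Why: Hydride reduction of the ester to the primary alcohol leaves the β-stereocentre untouched, because no bond to it is involved and it cannot enolise.

**Step 3**
Reactants: 4, 5 (p-toluenesulfonyl chloride)
Product: 6 ((S)-3-methylpentyl tosylate)
Conditions: TsCl (1.2 equiv), Et3N (1.5 equiv), DMAP (5 mol%), CH2Cl2, 0 °C → rt, 12 h.
Reagents that add atoms: TsCl, Cc1ccc(cc1)S(=O)(=O)Cl.
Why: Sulfonylation of the primary alcohol makes a non-volatile electrophile that is suited to Cu-catalysed coupling.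

**Step 4**
Reactants: 6, 7 (1-bromo-5-chloropentane)
Product: 8 ((S)-1-chloro-8-methyldecane)
Conditions: (i) 7 (1.5 equiv), Mg turnings, THF, rt, to give ClC5H10MgBr; (ii) add 6 and Li2CuCl4 (3 mol%), THF, −10 °C → rt, 12 h.
Reagents that add atoms: 1-bromo-5-chloropentane, ClCCCCCBr.
Why: Mg inserts selectively into the C–Br bond. The Kochi-type Cu-catalysed SN2 coupling of the Grignard reagent with the primary tosylate forms the C(sp3)–C(sp3) bond and leaves the alkyl chloride intact. The stereocentre is three carbons from the reacting carbon and is unchanged.

**Step 5**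
Reactants: 9 (12-bromododecan-1-ol), 10 (TBSCl)
Product: 11 (tert-butyl((12-bromododecyl)oxy)dimethylsilane)
Conditions: TBSCl (1.1 equiv), imidazole (2.2 equiv), DMF, rt, 4 h.
Reagents that add atoms: TBSCl, CC(C)(C)[Si](C)(C)Cl.
Why: Silylation masks the OH so that the later Grignard coupling is compatible. TBS is used rather than THP to avoid a new diastereomeric centre.

**Step 6**
Reactants: 8, 11
Product: 12 ((S)-tert-butyldimethyl((20-methyldocosyl)oxy)silane)
Conditions: (i) 8, Mg turnings (1.5 equiv), 1,2-dibromoethane (cat.), THF, reflux, 3 h; (ii) cool to −10 °C, add 11 (0.8 equiv relative to 8) and Li2CuCl4 (3 mol%), then warm to rt, 12 h.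
Reagents that add atoms: none beyond the reactants.
Why: The primary alkyl chloride gives a Grignard reagent under forcing Mg activation, and Li2CuCl4-catalysed coupling with the primary bromide 11 joins 7 + 12 = 19 CH2 between the stereocentre and oxygen. The silyl ether survives the Grignard reagent, and the stereocentre is remote from the reacting carbons.

**Step 7**
Reactant: 12
Product: 13 ((S)-20-methyldocosan-1-ol)
Conditions: AcCl (0.2 equiv, generates HCl), MeOH/THF 1:1, 0 °C → rt, 3 h; chromatography (hexanes/EtOAc) to remove any hydrocarbon homodimer.
Reagents that add atoms: none.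
Why: Acid-catalysed methanolysis of the primary TBS ether gives the free alcohol, and there is no other functional group to react.

**Step 8**
Reactants: 13, 14 (methyl 2,3-dihydroxybenzoate)
Product: 15 (Gentiside B)
Conditions: 14 (3 equiv), immobilised Candida antarctica lipase B (Novozym 435, 200 wt% relative to 13), 4 Å molecular sieves, toluene (0.1 M), 65 °C, Ar, 48–72 h; filter off the enzyme and purify on silica (hexanes/EtOAc).
Reagents that add atoms: methyl 2,3-dihydroxybenzoate (acyl donor), COC(=O)c1cccc(O)c1O.
Why: Lipase-catalysed transesterification (a hydrolase, EC 3.1.1.3) acylates only the primary aliphatic alcohol through a serine acyl-enzyme. The phenolic OH groups are not acylated, so no protection is needed, and the sieves remove MeOH to drive the reaction. No bond to the stereocentre is touched, so it stays (S).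

## Compound list
1 | ethyl (E)-pent-2-enoate | CC/C=C/C(=O)OCC | starting material
2 | methylmagnesium bromide | C[Mg]Br | starting material
3 | ethyl (S)-3-methylpentanoate | CC[C@H](C)CC(=O)OCC | intermediate
4 | (S)-3-methylpentan-1-ol | CC[C@H](C)CCO | intermediate
5 | p-toluenesulfonyl chloride | Cc1ccc(cc1)S(=O)(=O)Cl | starting material
6 | (S)-3-methylpentyl tosylate | CC[C@H](C)CCOS(=O)(=O)c1ccc(C)cc1 | intermediate
7 | 1-bromo-5-chloropentane | ClCCCCCBr | starting material
8 | (S)-1-chloro-8-methyldecane | CC[C@H](C)CCCCCCCCl | intermediate
9 | 12-bromododecan-1-ol | OCCCCCCCCCCCCBr | starting material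
10 | tert-butyldimethylsilyl chloride | CC(C)(C)[Si](C)(C)Cl | starting material
11 | tert-butyl((12-bromododecyl)oxy)dimethylsilane | CC(C)(C)[Si](C)(C)OCCCCCCCCCCCCBr | intermediate
12 | (S)-tert-butyldimethyl((20-methyldocosyl)oxy)silane | CC[C@H](C)CCCCCCCCCCCCCCCCCCCO[Si](C)(C)C(C)(C)C | intermediate
13 | (S)-20-methyldocosan-1-ol | CC[C@H](C)CCCCCCCCCCCCCCCCCCCO | intermediate
14 | methyl 2,3-dihydroxybenzoate | COC(=O)c1cccc(O)c1O | starting material
15 | Gentiside B, (S)-20-methyldocosyl 2,3-dihydroxybenzoate | CC[C@H](C)CCCCCCCCCCCCCCCCCCCOC(=O)c1cccc(O)c1O | target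

## Totals
- Total steps: 8.
- Longest linear sequence: 7 steps (1 → 3 → 4 → 6 → 8 → 12 → 13 → 15).

## Three steps most likely to fail
1. **Step 8 (lipase esterification).** The ortho-hydroxy benzoate is a poor acyl donor for the enzyme, so conversion may stall.
   - Fallback: change to a chemical route. Esterify alcohol 13 with 2,3-bis(benzyloxy)benzoyl chloride (Et3N, DMAP, CH2Cl2), then remove the benzyl groups by H2, Pd/C.
2. **Step 1 (asymmetric conjugate addition).** The ee for an ethyl β-substituent may be below the needed level, or 1,2-addition may compete.
   - Fallback: change the method to asymmetric hydrogenation of (E)-3-methylpent-2-enoic acid with an Ir/spiro-phosphine-oxazoline catalyst (H2, base). This gives (S)-3-methylpentanoic acid, which is esterified and carried into Step 2.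
3. **Step 6 (Grignard formation from the chloride and Cu coupling).** Mg insertion into the chloride may be incomplete, or Wurtz homodimer may form.
   - Fallback: reverse the polarity of the coupling. Convert chloride 8 to the iodide (NaI, acetone), make BrMg(CH2)12OTBS from 11, and couple that Grignard reagent with the iodide under Li2CuCl4 catalysis.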